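Start with the easy flask, larch, where everything goes in together, and count product per enzyme.

| flask | starting material | second substrate | enzyme | remark | time |
|---|---|---|---|---|---|
| south | 10 mM | 30 mM | 1 µM | run made earlier |  |
| north-east | 10 mM | 15 mM | 1 µM | run made earlier |  |
| east | 10 mM | 22 mM | 1 µM | run made earlier |  |
| larch | 10 mM | 30.0 mM | 1.0 µM | everything together at the start | 40 min |
| birch | 10 mM | 30.0 mM (in portions, 4, over 8.0 min) | 1.0 µM | first portion at the start, last at 8.0 min | 40 min |
| ash | 10 mM (fed, over 8.0 min) | 30.0 mM | 1.0 µM | all else is in the flask from the start; the feed brings no volume worth counting | 40 min |
| elm | 10 mM | 30.0 mM (fed, over 8.0 min) | 1.0 µM | all else is in the flask from the start; the feed brings no volume worth counting | 40 min |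

| run | time / min | product / % | starting material / % |
|---|---|---|---|
| south | 3.00 | 5 | 101 |
| south | 8.00 | 9 | 96 |
| south | 15.0 | 11 | 89 |
| south | 25.0 | 17 | 80 |
| north-east | 3.00 | 2 | 97 |
| north-east | 8.00 | 10 | 95 |
| north-east | 15.0 | 9 | 89 |
| north-east | 40.0 | 30 | 70 |
| east | 5.00 | 4 | 97 |
| east | 15.0 | 11 | 90 |
| east | 25.0 | 24 | 81 |
| east | 40.0 | 30 | 67 |

(readings scatter by 2 percentage points)

1. the flask that comes out highest in amount of product, in percent of the starting material charged, or "all alike" when all lie within 1.5 percentage points (larch / birch / ash / elm / all alike)
2. product at the end, in percent of the starting material charged, larch
3. product at the end, in percent of the starting material charged, birch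
4. product at the end, in percent of the starting material charged, ash
5. product at the end, in percent of the starting material charged, elm



The earlier runs show little effect of second substrate. At 40.0 min the north-east run, with 15 mM of it, and the east run, with 22 mM, both read 30% product. At 25.0 min starting material reads 80% in the south run and 81% in the east run. The curves run close to straight, so the enzyme seems to work at a steady pace. From the product and the loss of starting material at 40.0 min, in those two runs, the product made per enzyme per minute reads 76.9 /min. We carry this turnover, an apparent kcat, as the main step: product equals turnover times [enzyme] times time. For larch, our reckoning gives 30.8% of the charge.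

Now add the dosing, as a correction. A dosed flask spends a window below the tested range, and we price that window as turnover times [enzyme] times window, as if the enzyme stood idle throughout. Birch has had less than 15 mM of second substrate added until 2.67 min, priced at 2.1 percentage points. Elm has had that much fed after 4.00 min, priced at 3.1 points. Ash has had 6.70 mM of starting material fed, the lowest level read, after 5.36 min, priced at 4.1 points. By this reckoning, to stay within 1.5 points of larch, the enzyme must keep up on average 26.8% of its pace in the birch window, 51.6% in elm and 63.4% in ash. Within their scatter of 2 points, the readings show no slowing at the edge of these windows, so we expect that much and call the flasks equal.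

The forecast says all alike, with larch 31%, birch 30.7%, ash 30% and elm 30%. Its ground is that the curves at 15 mM, 22 mM and 30 mM of second substrate coincide, “so the rate does not depend on it in this range”.

The flasks give 31.9% for larch, 31.3% for birch, 31.1% for ash and 31.0% for elm, so the answer is all alike, and each lies inside the forecast's range. Elm stands lowest, 0.95 points under larch, which is less than the margin of 1.5 points and 30.6% of its window's price. second substrate + starting complex ⇌ ternary complex (K = 458 /M, k = 14300 /M/s); second substrate + enzyme → spent catalyst (k = 0.439 /M/min); second substrate ⇌ dormant form (K = 0.950, k = 0.0104 /min); starting material + enzyme ⇌ starting complex (K = 280 /M, k = 27000 /M/s); ternary complex → enzyme + product (k = 92.3 /min)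

For the neighbour of ash with 17 mM of starting material, we apply the same turnover: 3.08 mM of product, or 18.1% of its charge. That flask gives 18.9%.

(Readings and results are calculated with constants of no real substance, and the scatter is random.)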